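(Its constants stand for no real mixture; no experiment stands behind them.)

Watch how far L in north-west sinks below the part of its charge that E cannot take.

all flasks: L 44 mM; D 13.2 mM; J 0.22 mM; time 4.0 min

| flask | E |
|---|---|
| north-east | 44.0 mM |
| north-west | 12.0 mM |

    L + J → X + Z (k1 = 0.891 L mol⁻¹ s⁻¹)
    L + X → Z + X, rate k2*[X]*[L] (k2 = 15.9 L mol⁻¹ s⁻¹)
    X + D → X.D (k3 = 0.355 L mol⁻¹ s⁻¹)
    E + L → E.L (k4 = 0.966 L mol⁻¹ s⁻¹)

* which of the two ends with the longer chains by the average number of monomer units in a chain (chains begun, living or dead) ("neither" if they lie within 10%) (north-east / north-west / neither)
* average number of monomer units in a chain (chains begun, living or dead) at the end, north-east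
* average number of monomer units in a chain (chains begun, living or dead) at the end, north-west

- the average divides the monomer in chains by the number of chains begun, living and dead together
- run time (north-east): 4.0 min

I reckon in fractions of the L charge. In north-west the E charge is smaller than the L charge, leaving a surplus s = 0.727. E falls with a time constant of 32.3 s and J with 35.1 s, each shorter than the run of 240 s. So I start north-west with s of free L and the J charge as living ends. The logarithm of L then falls at the propagation constant times X, and this integrates at once. If the ends never died:

first dose = 15.9 L mol⁻¹ s⁻¹ × 0.22 mM × 240 s = 0.840

Z = s × (1 − exp(−dose)), and length = Z × L charge / J charge = 82.6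

That link is weak, since X is lost to D on a time constant of 213 s, shorter than the run. D stands at 60.0 times the J charge, so the loss of X is pseudo-first-order, at 0.00469 s⁻¹. Over the run an end counts for an effective 144 s, less than the full time. Reforged:

dose = 15.9 L mol⁻¹ s⁻¹ × 0.22 mM × 144 s = 0.504

The dose is the propagation constant times the time integral of X, the logarithm by which X cuts free L.

north-west length = 57.6

In north-east the E charge equals the L charge, so the surplus is 0 and I do not use the rule there. For north-east I take L to follow a hyperbola, with L and E falling together. By that estimate an end present from the start meets 39.8 units, averaging over late starts gives 27.7, and the survival share 0.600 gives my rougher 16.6.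

The forecast says 19 for north-east, above mine, and 57 for north-west, just below mine, and it names north-west: “chains grow for longer and roughly three times as far”.

The run gives 17.9 in north-east and 56.3 in north-west, so north-west holds the longer chains. North-west keeps 44.8% of its L at 4.00 min, and s × exp(−dose) is 43.9%. For the neighbour of north-west charged with 0.37 mM of J I reckon a dose of 0.848, which gives 31.1% of L and a length of 49.4. That neighbour, when run, ends with 32% of its L and a length of 48.7.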